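# Proposed total synthesis of (S)-wailupemycin F

**Retrosynthetic overview**
- Ring B holds a β-hydroxy ketone (C1 ketone, C3 carbinol). Cutting C2–C3 (aldol retron) gives a keto aldehyde with an acetyl group on C8a and a CH2CHO group on C4a; ring B is closed last and C3 is set in that step.
- The CH2CHO group comes from oxidative cleavage of a C4a allyl group, and the C8a acetyl group from an aryl triflate by Stille coupling. Both derive from one phenol through a Claisen rearrangement, which fixes their ortho relationship.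
- The pyranone ring on C5 is built before ring B from a formyl group (vinylogous aldol with a dioxinone, oxidation, acylketene cyclisation) and is carried as its benzyl ether.
- Ring A is bought as 2-bromo-5-hydroxy-4-methoxybenzaldehyde; the phenyl ring on C6 is attached first by Suzuki coupling.
- BCl3 finally frees the C8 phenol and the pyranone hydroxyl.

Key step: step 11

Remark: the target is (3S), which requires attack on the Re face of the aldehyde carbon; the (S,S)-ligand is specified on the assumption that the ring-closing aldol follows the facial preference of intermolecular aryl methyl ketone additions, and the (R,R)-ligand is equally available if the tether inverts it.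

**Step 1**
Reactants: 1 2-bromo-5-hydroxy-4-methoxybenzaldehyde; 2 phenylboronic acid
Product: 3 4-hydroxy-5-methoxybiphenyl-2-carbaldehyde
Conditions: Pd(PPh3)4 (3 mol%), K2CO3 (3 equiv), 1,4-dioxane/H2O 4:1, 90 °C
Reagents that add atoms: none
Why: Suzuki–Miyaura coupling of an aryl bromide activated by its ortho formyl group, the phenol being carried as its phenoxide; the bromide position places the phenyl group on the future C6.

**Step 2**
Reactants: 3 4-hydroxy-5-methoxybiphenyl-2-carbaldehyde; 4 allyl bromide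
Product: 5 4-(allyloxy)-5-methoxybiphenyl-2-carbaldehyde
Conditions: K2CO3, DMF, 50 °C
Reagents that add atoms: none
Why: Williamson ether synthesis on the only hydroxyl group of the molecule.

**Step 3**
Reactants: 5 4-(allyloxy)-5-methoxybiphenyl-2-carbaldehyde
Product: 7 3-allyl-4-hydroxy-5-methoxybiphenyl-2-carbaldehyde, via ortho-dienone 6 (not isolated)
Conditions: 1,2-dichlorobenzene, 180 °C, sealed tube, argon
Reagents that add atoms: none
Why: Aromatic Claisen rearrangement ([3,3]-sigmatropic shift, then tautomerisation); one ortho position carries the methoxy group and the para position the phenyl group, so the allyl group can only settle on the carbon between the phenol and the formyl group, the future C4a.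

**Step 4**
Reactants: 7 3-allyl-4-hydroxy-5-methoxybiphenyl-2-carbaldehyde
Product: 8 3-allyl-2-formyl-5-methoxybiphenyl-4-yl trifluoromethanesulfonate
Conditions: Tf2O, pyridine, CH2Cl2, 0 °C to rt
Reagents that add atoms: trifluoromethanesulfonic anhydride, O=S(=O)(OS(=O)(=O)C(F)(F)F)C(F)(F)F
Why: O-Sulfonylation of the phenol; the triflate masks the oxygen through steps 5 to 8 and is the handle for the later C8a–C1 bond.

**Step 5**
Reactants: 8 3-allyl-2-formyl-5-methoxybiphenyl-4-yl trifluoromethanesulfonate; 9 2,2,6-trimethyl-4H-1,3-dioxin-4-one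
Product: 10 3-allyl-2-[2-(2,2-dimethyl-4-oxo-4H-1,3-dioxin-6-yl)-1-hydroxyethyl]-5-methoxybiphenyl-4-yl trifluoromethanesulfonate (racemic)
Conditions: 9 (1.2 equiv), LDA (1.1 equiv), THF, −78 °C; then 8, −78 °C; AcOH quench at −78 °C
Reagents that add atoms: none
Why: Vinylogous aldol addition of the lithium dienolate of the dioxinone through its γ-carbon to a non-enolisable aryl aldehyde; the new carbinol centre forms as a racemate and is erased in step 6.

**Step 6**
Reactants: 10 3-allyl-2-[2-(2,2-dimethyl-4-oxo-4H-1,3-dioxin-6-yl)-1-hydroxyethyl]-5-methoxybiphenyl-4-yl trifluoromethanesulfonate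
Product: 11 3-allyl-2-[(2,2-dimethyl-4-oxo-4H-1,3-dioxin-6-yl)acetyl]-5-methoxybiphenyl-4-yl trifluoromethanesulfonate
Conditions: Dess–Martin periodinane, CH2Cl2, rt
Reagents that add atoms: none
Why: Dess–Martin oxidation of a secondary benzylic alcohol under near-neutral conditions that leave the dioxinone, the triflate and the alkene untouched.

**Step 7**
Reactants: 11 3-allyl-2-[(2,2-dimethyl-4-oxo-4H-1,3-dioxin-6-yl)acetyl]-5-methoxybiphenyl-4-yl trifluoromethanesulfonate
Product: 13 3-allyl-2-(4-hydroxy-2-oxo-2H-pyran-6-yl)-5-methoxybiphenyl-4-yl trifluoromethanesulfonate, via acylketene 12 (not isolated)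
Conditions: toluene (0.02 M), 110 °C
Reagents that add atoms: none
Why: Dioxinone thermolysis (retro-[4+2] loss of acetone) gives an acylketene that is captured by the enol oxygen of the aryl ketone, closing the 4-hydroxy-2-pyranone ring.

**Step 8**
Reactants: 13 3-allyl-2-(4-hydroxy-2-oxo-2H-pyran-6-yl)-5-methoxybiphenyl-4-yl trifluoromethanesulfonate
Product: 14 3-allyl-2-[4-(benzyloxy)-2-oxo-2H-pyran-6-yl]-5-methoxybiphenyl-4-yl trifluoromethanesulfonate
Conditions: BnBr, K2CO3, DMF, rt
Reagents that add atoms: benzyl bromide, BrCc1ccccc1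
Why: Williamson-type O-alkylation of the acidic vinylogous carboxylic acid at O4, which removes the proton that would otherwise quench the zinc catalyst of step 11.

**Step 9**
Reactants: 14 3-allyl-2-[4-(benzyloxy)-2-oxo-2H-pyran-6-yl]-5-methoxybiphenyl-4-yl trifluoromethanesulfonate; 15 tributyl(1-ethoxyvinyl)stannane
Product: 17 6-(4-acetyl-3-allyl-5-methoxybiphenyl-2-yl)-4-(benzyloxy)-2H-pyran-2-one, via enol ether 16 (not isolated)
Conditions: Pd(PPh3)4 (5 mol%), LiCl (3 equiv), 1,4-dioxane, 100 °C; then 1 M HCl, THF, rt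
Reagents that add atoms: water, O
Why: Stille coupling of the aryl triflate with an acetyl anion equivalent (chloride assisting transmetalation at the arylpalladium triflate), then mild acid hydrolysis of the α-aryl enol ether to the methyl ketone; the benzyloxypyranone tolerates both stages.

**Step 10**
Reactants: 17 6-(4-acetyl-3-allyl-5-methoxybiphenyl-2-yl)-4-(benzyloxy)-2H-pyran-2-one
Product: 19 2-{4-acetyl-2-[4-(benzyloxy)-2-oxo-2H-pyran-6-yl]-5-methoxybiphenyl-3-yl}acetaldehyde, via diol 18 (not isolated)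
Conditions: OsO4 (2 mol%), NaIO4 (4 equiv), 2,6-lutidine, 1,4-dioxane/H2O 3:1, rt; used at once
Reagents that add atoms: osmium tetroxide (oxygen carrier), O=[Os](=O)(=O)=O; sodium periodate (terminal oxidant), [Na+].[O-]I(=O)(=O)=O
Why: Lemieux–Johnson oxidation; the isolated terminal alkene should be dihydroxylated much faster than the conjugated, electron-poor pyranone double bonds, and periodate cleavage releases the sensitive arylacetaldehyde under buffered, near-neutral conditions.

**Step 11**
Reactants: 19 2-{4-acetyl-2-[4-(benzyloxy)-2-oxo-2H-pyran-6-yl]-5-methoxybiphenyl-3-yl}acetaldehyde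
Product: 20 (3S)-5-[4-(benzyloxy)-2-oxo-2H-pyran-6-yl]-3-hydroxy-8-methoxy-6-phenyl-3,4-dihydronaphthalen-1(2H)-one
Conditions: (S,S)-ProPhenol [(S,S)-2,6-bis{[2-(hydroxydiphenylmethyl)pyrrolidin-1-yl]methyl}-4-methylphenol] (20 mol%), ZnEt2 (40 mol%), Ph3P=S (20 mol%), 4 Å MS, THF, −20 °C, 19 added by syringe pump (0.01 M final); pH 7 buffer quench at −20 °C
Reagents that add atoms: none
Why: Proposed new method: the dinuclear zinc complex formed from ZnEt2 and the ligand is expected to enolise the C1 acetyl group at one zinc alkoxide site (the C8 methoxy oxygen offering a chelating contact) while the second zinc binds the C3 aldehyde, so that C2 adds to C3 inside the chiral pocket and proton transfer from fresh substrate releases 20 and returns the catalyst; the closest known reaction is the intermolecular direct aldol addition of aryl methyl ketones to aldehydes with the same type of catalyst, which has not been shown in a ring-forming sense. Ring B closes through C2–C3 in a 6-(enolendo)-exo-trig aldol mode; the opposite polarity, C4 of the aldehyde enolate attacking C1, would give a cyclobutanol and is no competitor. The C3 stereocentre is set by catalyst control of the aldehyde face: attack on the Re face (O > C4 > H) gives (S), taken here to be the face preferred with the (S,S)-ligand by analogy with the intermolecular additions. The step needs ketone enolisation to win over enolisation at the more acidic aldehyde α-carbon C4 and needs the aldol to survive: the zinc aldehyde enolate forms reversibly and has no cyclisation channel, so material should drain through the ketone enolate, slow addition at high dilution holds back intermolecular self-condensation, and dehydration to the naphthol is held back by working below 0 °C with only zinc alkoxide bases and quenching into buffer.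

**Step 12**
Reactants: 20 (3S)-5-[4-(benzyloxy)-2-oxo-2H-pyran-6-yl]-3-hydroxy-8-methoxy-6-phenyl-3,4-dihydronaphthalen-1(2H)-one
Product: 21 wailupemycin F, (3S)-3,8-dihydroxy-5-(4-hydroxy-2-oxo-2H-pyran-6-yl)-6-phenyl-3,4-dihydronaphthalen-1(2H)-one
Conditions: BCl3 (1 M in CH2Cl2, 6 equiv), CH2Cl2, −78 to −20 °C; pH 7 phosphate buffer quench at −78 °C
Reagents that add atoms: none
Why: Lewis acid ether cleavage: BCl3 chelated between the C1 carbonyl and the peri methoxy group should remove the methyl group by chloride attack and cleave the benzyl vinylogous ester likewise, while the C3 hydroxyl is held as a borate and the low temperature disfavours β-elimination; C3 is not touched.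

**Compound list**
1 | 2-bromo-5-hydroxy-4-methoxybenzaldehyde | O=Cc1cc(O)c(OC)cc1Br | starting material
2 | phenylboronic acid | OB(O)c1ccccc1 | starting material
3 | 4-hydroxy-5-methoxybiphenyl-2-carbaldehyde | O=Cc1cc(O)c(OC)cc1-c1ccccc1 | intermediate
4 | allyl bromide | C=CCBr | starting material
5 | 4-(allyloxy)-5-methoxybiphenyl-2-carbaldehyde | O=Cc1cc(OCC=C)c(OC)cc1-c1ccccc1 | intermediate
6 | 6-allyl-4-methoxy-5-oxo-2-phenylcyclohexa-1,3-diene-1-carbaldehyde (racemic ortho-dienone, not isolated) | O=C1C(OC)=CC(c2ccccc2)=C(C=O)C1CC=C | intermediate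
7 | 3-allyl-4-hydroxy-5-methoxybiphenyl-2-carbaldehyde | O=Cc1c(CC=C)c(O)c(OC)cc1-c1ccccc1 | intermediate
8 | 3-allyl-2-formyl-5-methoxybiphenyl-4-yl trifluoromethanesulfonate | O=Cc1c(CC=C)c(OS(=O)(=O)C(F)(F)F)c(OC)cc1-c1ccccc1 | intermediate
9 | 2,2,6-trimethyl-4H-1,3-dioxin-4-one | CC1=CC(=O)OC(C)(C)O1 | starting material
10 | 3-allyl-2-[2-(2,2-dimethyl-4-oxo-4H-1,3-dioxin-6-yl)-1-hydroxyethyl]-5-methoxybiphenyl-4-yl trifluoromethanesulfonate (racemic) | OC(CC1=CC(=O)OC(C)(C)O1)c1c(CC=C)c(OS(=O)(=O)C(F)(F)F)c(OC)cc1-c1ccccc1 | intermediate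
11 | 3-allyl-2-[(2,2-dimethyl-4-oxo-4H-1,3-dioxin-6-yl)acetyl]-5-methoxybiphenyl-4-yl trifluoromethanesulfonate | O=C(CC1=CC(=O)OC(C)(C)O1)c1c(CC=C)c(OS(=O)(=O)C(F)(F)F)c(OC)cc1-c1ccccc1 | intermediate
12 | 3-allyl-2-(3,5-dioxopent-4-enoyl)-5-methoxybiphenyl-4-yl trifluoromethanesulfonate (acylketene, not isolated) | O=C=CC(=O)CC(=O)c1c(CC=C)c(OS(=O)(=O)C(F)(F)F)c(OC)cc1-c1ccccc1 | intermediate
13 | 3-allyl-2-(4-hydroxy-2-oxo-2H-pyran-6-yl)-5-methoxybiphenyl-4-yl trifluoromethanesulfonate | O=c1cc(O)cc(-c2c(CC=C)c(OS(=O)(=O)C(F)(F)F)c(OC)cc2-c2ccccc2)o1 | intermediate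
14 | 3-allyl-2-[4-(benzyloxy)-2-oxo-2H-pyran-6-yl]-5-methoxybiphenyl-4-yl trifluoromethanesulfonate | O=c1cc(OCc2ccccc2)cc(-c2c(CC=C)c(OS(=O)(=O)C(F)(F)F)c(OC)cc2-c2ccccc2)o1 | intermediate
15 | tributyl(1-ethoxyvinyl)stannane | C=C(OCC)[Sn](CCCC)(CCCC)CCCC | starting material
16 | 6-[3-allyl-4-(1-ethoxyvinyl)-5-methoxybiphenyl-2-yl]-4-(benzyloxy)-2H-pyran-2-one (not isolated) | C=C(OCC)c1c(OC)cc(-c2ccccc2)c(-c2cc(OCc3ccccc3)cc(=O)o2)c1CC=C | intermediate
17 | 6-(4-acetyl-3-allyl-5-methoxybiphenyl-2-yl)-4-(benzyloxy)-2H-pyran-2-one | CC(=O)c1c(OC)cc(-c2ccccc2)c(-c2cc(OCc3ccccc3)cc(=O)o2)c1CC=C | intermediate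
18 | 6-[4-acetyl-3-(2,3-dihydroxypropyl)-5-methoxybiphenyl-2-yl]-4-(benzyloxy)-2H-pyran-2-one (racemic, not isolated) | CC(=O)c1c(OC)cc(-c2ccccc2)c(-c2cc(OCc3ccccc3)cc(=O)o2)c1CC(O)CO | intermediate
19 | 2-{4-acetyl-2-[4-(benzyloxy)-2-oxo-2H-pyran-6-yl]-5-methoxybiphenyl-3-yl}acetaldehyde | CC(=O)c1c(OC)cc(-c2ccccc2)c(-c2cc(OCc3ccccc3)cc(=O)o2)c1CC=O | intermediate
20 | (3S)-5-[4-(benzyloxy)-2-oxo-2H-pyran-6-yl]-3-hydroxy-8-methoxy-6-phenyl-3,4-dihydronaphthalen-1(2H)-one | O=C1C[C@@H](O)Cc2c1c(OC)cc(-c1ccccc1)c2-c1cc(OCc2ccccc2)cc(=O)o1 | intermediate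
21 | wailupemycin F, (3S)-3,8-dihydroxy-5-(4-hydroxy-2-oxo-2H-pyran-6-yl)-6-phenyl-3,4-dihydronaphthalen-1(2H)-one | O=C1C[C@@H](O)Cc2c1c(O)cc(-c1ccccc1)c2-c1cc(O)cc(=O)o1 | target

**Step count**
Total: 12 steps. Longest linear sequence: 12 steps (1 to 21).

**Steps most likely to fail**

Step 11. What may go wrong: enolisation at the aldehyde α-carbon C4 may outrun ketone enolisation and lead to intermolecular self-condensation; facial discrimination at C3 may be insufficient; the aldolate may dehydrate and ring B aromatise. The fallback uses known chemistry only, sets out from 14 and rejoins the route at 20; ring B is then closed at C8a–C1 and C3 is set by a reagent-controlled allylboration.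
- Lemieux–Johnson cleavage of 14 (OsO4 cat., NaIO4, 2,6-lutidine, dioxane/H2O) should give, through the diol F1, the arylacetaldehyde F2.
- Brown allylboration with (+)-B-allyldiisopinocampheylborane (Et2O, −78 °C, ethanolamine work-up) should give the (R)-homoallylic alcohol F3, whose carbinol carbon is the future C3 in the required spatial arrangement.
- TBSOTf and 2,6-lutidine give the silyl ether F4.
- An intramolecular Heck reaction of the aryl triflate (Pd(OAc)2, dppp, K2CO3, DMF, 80 °C; 6-exo-trig) closes ring B to the exocyclic alkene F5.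
- A second Lemieux–Johnson cleavage, through the diol F6, turns the methylidene group into the C1 ketone of the silyl-protected tetralone F7.
- HF·pyridine in THF then gives 20.

Step 9. What may go wrong: oxidative addition and transmetalation at the di-ortho-substituted triflate may be slow, so that triflate hydrolysis and migration of the allyl double bond into conjugation compete. The fallback sets out from 14 and rejoins the route at 19, replacing steps 9 and 10.
- Suzuki–Miyaura coupling with isopropenylboronic acid pinacol ester (Pd(OAc)2, SPhos, K3PO4, toluene/H2O, 80 °C), a coupling that copes well with hindered electrophiles, should give the isopropenyl arene F8.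
- One Lemieux–Johnson oxidation then cleaves both alkenes, through the tetraol F9, so that the acetyl and the acetaldehyde groups appear together in 19.

Step 12. What may go wrong: the C3 hydroxyl (as its borate) may undergo β-elimination under the Lewis acid, followed by aromatisation of ring B; ether cleavage may be incomplete at temperatures low enough to prevent this. The fallback changes the protecting groups so that the last step is a neutral hydrogenolysis; it sets out from 17 and rejoins the route at 21.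
- BCl3 (CH2Cl2, −78 to 0 °C) cleaves both ethers at this robust stage to give the phenol pyranol F10.
- BnBr, K2CO3, DMF, 60 °C gives the bis(benzyl ether) F11.
- Lemieux–Johnson cleavage, through the diol F12, gives the keto aldehyde F13.
- The zinc–ProPhenol aldol of step 11 gives the dibenzyl tetralone F14.
- H2 (1 atm), Pd/C, EtOAc, rt gives 21.

**Further compounds**
F1 | step 11 | 2-[4-(benzyloxy)-2-oxo-2H-pyran-6-yl]-3-(2,3-dihydroxypropyl)-5-methoxybiphenyl-4-yl trifluoromethanesulfonate (racemic diol, not isolated) | OCC(O)Cc1c(OS(=O)(=O)C(F)(F)F)c(OC)cc(-c2ccccc2)c1-c1cc(OCc2ccccc2)cc(=O)o1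
F2 | step 11 | 2-[4-(benzyloxy)-2-oxo-2H-pyran-6-yl]-5-methoxy-3-(2-oxoethyl)biphenyl-4-yl trifluoromethanesulfonate | O=CCc1c(OS(=O)(=O)C(F)(F)F)c(OC)cc(-c2ccccc2)c1-c1cc(OCc2ccccc2)cc(=O)o1
F3 | step 11 | 2-[4-(benzyloxy)-2-oxo-2H-pyran-6-yl]-3-[(2R)-2-hydroxypent-4-en-1-yl]-5-methoxybiphenyl-4-yl trifluoromethanesulfonate | C=CC[C@@H](O)Cc1c(OS(=O)(=O)C(F)(F)F)c(OC)cc(-c2ccccc2)c1-c1cc(OCc2ccccc2)cc(=O)o1
F4 | step 11 | 2-[4-(benzyloxy)-2-oxo-2H-pyran-6-yl]-3-[(2R)-2-(tert-butyldimethylsilyloxy)pent-4-en-1-yl]-5-methoxybiphenyl-4-yl trifluoromethanesulfonate | C=CC[C@@H](O[Si](C)(C)C(C)(C)C)Cc1c(OS(=O)(=O)C(F)(F)F)c(OC)cc(-c2ccccc2)c1-c1cc(OCc2ccccc2)cc(=O)o1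
F5 | step 11 | (3R)-5-[4-(benzyloxy)-2-oxo-2H-pyran-6-yl]-3-(tert-butyldimethylsilyloxy)-8-methoxy-1-methylidene-6-phenyl-1,2,3,4-tetrahydronaphthalene | C=C1C[C@@H](O[Si](C)(C)C(C)(C)C)Cc2c1c(OC)cc(-c1ccccc1)c2-c1cc(OCc2ccccc2)cc(=O)o1
F6 | step 11 | (3S)-5-[4-(benzyloxy)-2-oxo-2H-pyran-6-yl]-3-(tert-butyldimethylsilyloxy)-1-(hydroxymethyl)-8-methoxy-6-phenyl-1,2,3,4-tetrahydronaphthalen-1-ol (mixture at C1, not isolated) | OCC1(O)C[C@@H](O[Si](C)(C)C(C)(C)C)Cc2c1c(OC)cc(-c1ccccc1)c2-c1cc(OCc2ccccc2)cc(=O)o1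
F7 | step 11 | (3S)-5-[4-(benzyloxy)-2-oxo-2H-pyran-6-yl]-3-(tert-butyldimethylsilyloxy)-8-methoxy-6-phenyl-3,4-dihydronaphthalen-1(2H)-one | O=C1C[C@@H](O[Si](C)(C)C(C)(C)C)Cc2c1c(OC)cc(-c1ccccc1)c2-c1cc(OCc2ccccc2)cc(=O)o1
F8 | step 9 | 6-[3-allyl-5-methoxy-4-(prop-1-en-2-yl)biphenyl-2-yl]-4-(benzyloxy)-2H-pyran-2-one | CC(=C)c1c(OC)cc(-c2ccccc2)c(-c2cc(OCc3ccccc3)cc(=O)o2)c1CC=C
F9 | step 9 | 4-(benzyloxy)-6-[4-(1,2-dihydroxypropan-2-yl)-3-(2,3-dihydroxypropyl)-5-methoxybiphenyl-2-yl]-2H-pyran-2-one (stereoisomer mixture, not isolated) | CC(O)(CO)c1c(OC)cc(-c2ccccc2)c(-c2cc(OCc3ccccc3)cc(=O)o2)c1CC(O)CO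
F10 | step 12 | 6-(4-acetyl-3-allyl-5-hydroxybiphenyl-2-yl)-4-hydroxy-2H-pyran-2-one | CC(=O)c1c(O)cc(-c2ccccc2)c(-c2cc(O)cc(=O)o2)c1CC=C
F11 | step 12 | 6-[4-acetyl-3-allyl-5-(benzyloxy)biphenyl-2-yl]-4-(benzyloxy)-2H-pyran-2-one | CC(=O)c1c(OCc2ccccc2)cc(-c2ccccc2)c(-c2cc(OCc3ccccc3)cc(=O)o2)c1CC=C
F12 | step 12 | 6-[4-acetyl-5-(benzyloxy)-3-(2,3-dihydroxypropyl)biphenyl-2-yl]-4-(benzyloxy)-2H-pyran-2-one (racemic diol, not isolated) | CC(=O)c1c(OCc2ccccc2)cc(-c2ccccc2)c(-c2cc(OCc3ccccc3)cc(=O)o2)c1CC(O)CO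
F13 | step 12 | 2-{4-acetyl-5-(benzyloxy)-2-[4-(benzyloxy)-2-oxo-2H-pyran-6-yl]biphenyl-3-yl}acetaldehyde | CC(=O)c1c(OCc2ccccc2)cc(-c2ccccc2)c(-c2cc(OCc3ccccc3)cc(=O)o2)c1CC=O
F14 | step 12 | (3S)-8-(benzyloxy)-5-[4-(benzyloxy)-2-oxo-2H-pyran-6-yl]-3-hydroxy-6-phenyl-3,4-dihydronaphthalen-1(2H)-one | O=C1C[C@@H](O)Cc2c1c(OCc1ccccc1)cc(-c1ccccc1)c2-c1cc(OCc2ccccc2)cc(=O)o1
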